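**Retrosynthetic overview**
- The target is reached from its 7,4'-bis(MOM) ether 10. The strategic cut in 10 is the sp2–sp3 bond C5'–C1'', giving 5'-bromoisoflavone 8 and prenylboronate 9.
- The feature that carries the plan: the prenyl-bearing carbon C5' of ring B lies ortho to the C4' oxygen and meta to C1'. In homovanillic acid this is the position the free phenol activates (its para position is blocked by the side chain), so a bromine placed there at the start becomes the coupling handle.
- Bromide 8 comes from triol 7, and 7 from deoxybenzoin 4 by inserting one carbon (C2) between the benzylic CH2 and a ring A hydroxyl. Deoxybenzoin 4 comes from phloroglucinol 3 and bromo acid 2 by C-acylation.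
- Ring order: rings A and B are purchased; ring C (the pyranone) is the only ring formed, in step 3. The acid-sensitive prenyl chain enters only after all Lewis-acid steps.

Key step: step 5

Assumptions on the chemistry: bromination of homovanillic acid is taken to occur at C5, ortho to the free hydroxyl, as with vanillin and other 4-substituted guaiacols. Intermediates 5 and 6 are drawn without the BF2 chelate they carry in the flask. The alkene geometry of 5 and the relative configuration of 6 are not fixed; both elements disappear in 7.

**Step 1**
Reactants: 1 homovanillic acid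
Product: 2 2-(3-bromo-4-hydroxy-5-methoxyphenyl)acetic acid (5-bromohomovanillic acid)
Conditions: Br2 (1.0 equiv), AcOH, 15 °C → rt
Reagents that add atoms: bromine, BrBr
Why: Electrophilic aromatic bromination is steered by the free 4-hydroxyl, whose para position is occupied by the acetic acid chain, so bromine should enter at C5 ortho to it, as in the bromination of vanillin.

**Step 2**
Reactants: 2 5-bromohomovanillic acid; 3 phloroglucinol (anhydrous)
Product: 4 2-(3-bromo-4-hydroxy-5-methoxyphenyl)-1-(2,4,6-trihydroxyphenyl)ethanone
Conditions: BF3·OEt2 (neat), 85 °C; then aq NaOAc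
Reagents that add atoms: none
Why: Friedel–Crafts C-acylation of the symmetrical, highly nucleophilic phloroglucinol by the BF3-activated arylacetic acid should stop after one acyl group because the product is held as a deactivated chelate, and the bromoguaiacol ring is far less nucleophilic.

**Step 3**
Reactants: 4 the deoxybenzoin
Product: 7 5'-bromo-5,7,4'-trihydroxy-3'-methoxyisoflavone, via enaminone 5 (not isolated), via 2-(dimethylamino)isoflavanone 6 (not isolated)
Conditions: BF3·OEt2, DMF, then MsCl in DMF, 55–70 °C; aq NaOAc work-up
Reagents that add atoms: N,N-dimethylformamide, CN(C)C=O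
Why: Vilsmeier-type formylation of the activated methylene by the iminium salt formed from DMF and MsCl should give enaminone 5, whose ortho hydroxyl adds to the enamine carbon (6-endo oxa-Michael) to give 6, and loss of dimethylamine then leaves the pyranone ring C, the classical deoxybenzoin route to isoflavones.

**Step 4**
Reactants: 7 5'-bromo-5,7,4'-trihydroxy-3'-methoxyisoflavone
Product: 8 5'-bromo-5-hydroxy-3'-methoxy-7,4'-bis(methoxymethoxy)isoflavone
Conditions: MOMCl (2.4 equiv), iPr2NEt (3 equiv), CH2Cl2/DMF, 0 °C → rt
Reagents that add atoms: chloromethyl methyl ether, COCCl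
Why: Williamson-type O-alkylation with the highly reactive MOMCl should take the acidic 7- and 4'-hydroxyls, while the 5-hydroxyl, hydrogen-bonded to the C4 carbonyl, is much less nucleophilic and stays free under amine base.

**Step 5**
Reactants: 8 5'-bromo-5-hydroxy-3'-methoxy-7,4'-bis(methoxymethoxy)isoflavone; 9 prenylboronic acid pinacol ester (1.5 equiv)
Product: 10 5-hydroxy-3'-methoxy-7,4'-bis(methoxymethoxy)-5'-(3-methylbut-2-enyl)isoflavone
Conditions: Pd(OAc)2 (3 mol %), t-BuXPhos [2-di-tert-butylphosphino-2',4',6'-triisopropylbiphenyl] (6 mol %), K3PO4 (3 equiv, aq), MeCN, 70 °C, degassed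
Reagents that add atoms: none
Why: Pd(OAc)2 is reduced in the flask to a zerovalent palladium–phosphine complex that inserts into the C5'–Br bond of 8; base-assisted transmetalation from boronate 9 gives aryl(allyl)palladium species that interconvert by sigma–pi–sigma shifts, and reductive elimination forms the C5'–C1'' bond. The closest known reaction type is the Suzuki–Miyaura coupling of aryl bromides with 3,3-disubstituted allylboronates under ligand control. No ring is closed and no stereocentre is created; the new alkene carries two identical methyl groups, so no geometry is at stake. The selectivity needed is coupling at the CH2 (alpha) terminus over the quaternary (gamma) terminus, which would give the 1,1-dimethylallyl isomer; the di-tert-butylbiarylphosphine should secure it, since its bulk disfavours a tertiary carbon–palladium bond and elimination then proceeds from the primary sigma-allyl form. The substrate helps: C5' has only one substituted ortho neighbour, the MOM acetals and the chromone tolerate aqueous phosphate, and the chelated 5-hydroxyl is carried through as its phenoxide.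

**Step 6**
Reactants: 10 the prenylated bis(MOM) ether
Product: 11 2'-deoxypiscerythrone
Conditions: HCl (1.25 M in MeOH), THF, rt → 40 °C, monitored
Reagents that add atoms: none
Why: Acid-catalysed acetal exchange with methanol should release both MOM groups as dimethoxymethane under conditions mild enough that the prenyl alkene is neither hydrated nor cyclised onto the ortho 4'-hydroxyl.

**Compound list**
1 | homovanillic acid | COc1cc(CC(=O)O)ccc1O | starting material
2 | 2-(3-bromo-4-hydroxy-5-methoxyphenyl)acetic acid | COc1cc(CC(=O)O)cc(Br)c1O | intermediate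
3 | phloroglucinol | Oc1cc(O)cc(O)c1 | starting material
4 | 2-(3-bromo-4-hydroxy-5-methoxyphenyl)-1-(2,4,6-trihydroxyphenyl)ethanone | COc1cc(CC(=O)c2c(O)cc(O)cc2O)cc(Br)c1O | intermediate
5 | 2-(3-bromo-4-hydroxy-5-methoxyphenyl)-3-(dimethylamino)-1-(2,4,6-trihydroxyphenyl)prop-2-en-1-one (enaminone, alkene geometry not fixed) | CN(C)C=C(C(=O)c1c(O)cc(O)cc1O)c1cc(OC)c(O)c(Br)c1 | intermediate (not isolated)
6 | 3-(3-bromo-4-hydroxy-5-methoxyphenyl)-2-(dimethylamino)-5,7-dihydroxychroman-4-one (transient diastereomer mixture) | CN(C)C1Oc2cc(O)cc(O)c2C(=O)C1c1cc(OC)c(O)c(Br)c1 | intermediate (not isolated)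
7 | 5'-bromo-5,7,4'-trihydroxy-3'-methoxyisoflavone [3-(3-bromo-4-hydroxy-5-methoxyphenyl)-5,7-dihydroxy-4H-chromen-4-one] | COc1cc(-c2coc3cc(O)cc(O)c3c2=O)cc(Br)c1O | intermediate
8 | 5'-bromo-5-hydroxy-3'-methoxy-7,4'-bis(methoxymethoxy)isoflavone | COCOc1cc(O)c2c(=O)c(-c3cc(OC)c(OCOC)c(Br)c3)coc2c1 | intermediate
9 | prenylboronic acid pinacol ester [4,4,5,5-tetramethyl-2-(3-methylbut-2-enyl)-1,3,2-dioxaborolane] | CC(C)=CCB1OC(C)(C)C(C)(C)O1 | starting material
10 | 5-hydroxy-3'-methoxy-7,4'-bis(methoxymethoxy)-5'-(3-methylbut-2-enyl)isoflavone | COCOc1cc(O)c2c(=O)c(-c3cc(OC)c(OCOC)c(CC=C(C)C)c3)coc2c1 | intermediate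
11 | 2'-deoxypiscerythrone [5,7-dihydroxy-3-(4-hydroxy-3-methoxy-5-(3-methylbut-2-enyl)phenyl)-4H-chromen-4-one] | COc1cc(-c2coc3cc(O)cc(O)c3c2=O)cc(CC=C(C)C)c1O | target

**Total step count:** 6
**Longest linear sequence:** 6 steps (1 → 2 → 4 → 7 → 8 → 10 → 11)

**Steps most likely to fail**

1. Step 5. The allyl fragment may couple at its quaternary (gamma) terminus, the boronate may protodeboronate, or the electron-rich bromide may be reduced before transmetalation. Fallback, setting out from 8 and returning at 10: bromide 8 is coupled with allylboronic acid pinacol ester (Pd(PPh3)4, CsF, THF, 65 °C), where both termini of the allyl unit give the same product, to give 5'-allyl-5-hydroxy-3'-methoxy-7,4'-bis(methoxymethoxy)isoflavone F1. Olefin cross-metathesis of F1 with excess 2-methylbut-2-ene (second-generation Grubbs catalyst, RuCl2(=CHPh)(H2IMes)(PCy3), CH2Cl2, 40 °C) should then build the trisubstituted alkene and deliver 10.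

2. Step 6. While the acetals are cleaved, the acid may protonate the prenyl alkene, leading to cyclisation onto the freed ortho 4'-hydroxyl (chroman formation) or to addition of HCl or methanol across the double bond. Fallback, setting out from 7 and returning at 11: the acid-labile protecting groups are replaced by fluoride-labile ones. Triol 7 is silylated (TBSCl, imidazole, DMF, rt) at the two non-chelated hydroxyls to give 5'-bromo-7,4'-bis(tert-butyldimethylsilyloxy)-5-hydroxy-3'-methoxyisoflavone F2. F2 is coupled with 9 under the conditions of step 5 to give 7,4'-bis(tert-butyldimethylsilyloxy)-5-hydroxy-3'-methoxy-5'-(3-methylbut-2-enyl)isoflavone F3. Buffered fluoride (Bu4NF, AcOH, THF, 0 °C) should then release 11 without any Brønsted acid strong enough to touch the alkene. Partial loss of silyl groups during the basic coupling would be harmless, since all such species converge on 11 after the fluoride treatment.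

3. Step 1. Bromine may also attack C6, para to the methoxy group, or a second bromine may enter. Fallback, setting out from 1 and returning at 2: regiocontrol is moved from innate substituent effects to amine-directed ortho delivery on the masked acid. Fischer esterification of 1 (MeOH, cat. H2SO4, reflux) gives methyl homovanillate F4. Treatment with N-bromosuccinimide and catalytic iPr2NH in CH2Cl2 at 0 °C, where the hydrogen-bonded N-bromoamine hands bromine to the position next to the hydroxyl, should give methyl 2-(3-bromo-4-hydroxy-5-methoxyphenyl)acetate F5. Saponification (LiOH, THF/H2O, rt) returns acid 2.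

**Further compounds**
F1 | step 5 | 5'-allyl-5-hydroxy-3'-methoxy-7,4'-bis(methoxymethoxy)isoflavone | COCOc1cc(O)c2c(=O)c(-c3cc(OC)c(OCOC)c(CC=C)c3)coc2c1
F2 | step 6 | 5'-bromo-7,4'-bis(tert-butyldimethylsilyloxy)-5-hydroxy-3'-methoxyisoflavone | COc1cc(-c2coc3cc(O[Si](C)(C)C(C)(C)C)cc(O)c3c2=O)cc(Br)c1O[Si](C)(C)C(C)(C)C
F3 | step 6 | 7,4'-bis(tert-butyldimethylsilyloxy)-5-hydroxy-3'-methoxy-5'-(3-methylbut-2-enyl)isoflavone | COc1cc(-c2coc3cc(O[Si](C)(C)C(C)(C)C)cc(O)c3c2=O)cc(CC=C(C)C)c1O[Si](C)(C)C(C)(C)C
F4 | step 1 | methyl homovanillate | COC(=O)Cc1ccc(O)c(OC)c1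
F5 | step 1 | methyl 2-(3-bromo-4-hydroxy-5-methoxyphenyl)acetate | COC(=O)Cc1cc(Br)c(O)c(OC)c1
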